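**Retrosynthetic overview**
1. The route rests on this feature: in the ten-membered carbocycle C1–C10, the lactone carbinol C6 is allylic to the trisubstituted C4=C5 olefin (C15 oxygen cis to C6) and adjoins C7, which carries the C11–C12 carboxyl arm. C5–C6 is therefore cut to a C5 (Z)-iodoalkene and a C6 aldehyde (Nozaki–Hiyama–Kishi); the carbocycle closes first, the γ-lactone ring second by O6→C12 acyl transfer.
2. After ring closure: Eschenmoser methylenation of the lactone (C13), DDQ release of O8, angeloylation, desilylation.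
3. The seco-aldehyde comes from a C7=C11 enoate (cross metathesis of the C8 allylic ether with methyl acrylate) by vinylcuprate addition anti to the C8 ether; the vinyl group is then cleaved to the C6 aldehyde.
4. The 1,10-epoxide is set by hydroxyl-directed epoxidation of the 2S allylic alcohol, made by adding a C1 alkenyllithium to a C2 aldehyde, then oxidation and CBS reduction.
5. Fragments: the C2–C5/C15 iodoalkene aldehyde from propargyl alcohol (anti-allylmagnesiation, iodination); the C1/C7–C10/C14 iodide from (R)-2-vinyloxirane (acetylide opening, methylalumination).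

Key step: step 15

Remark: germacrane numbering of the target is used for all intermediates; C13 is added only after lactonisation, because an aldehyde bearing the acrylate on C7 could slip its double bond into conjugation, and (R)-2-vinyloxirane is taken as the purchasable source of C8.

**Route**

Step 1
Reactants: 1 propargyl alcohol; 2 allylmagnesium bromide
Product: 4 (Z)-2-(iodomethylene)pent-4-en-1-ol, via alkenylmagnesium alkoxide 3 (not isolated)
Conditions: 2 (2.5 equiv), CuI (10 mol%), Et2O, 0 °C to rt; then I2, THF, −78 to 0 °C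
Reagents that add atoms: iodine, II
Why: Copper-catalysed anti-carbomagnesiation of the propargylic alkoxide puts the allyl group on the internal carbon and magnesium on the terminal carbon cis to the chelating CH2O arm, so iodinolysis with retention gives the iodoalkene with iodine cis to C15.

Step 2
Reactants: 4 (Z)-2-(iodomethylene)pent-4-en-1-ol
Product: 5 (Z)-tert-butyl{[2-(iodomethylene)pent-4-en-1-yl]oxy}dimethylsilane
Conditions: TBSCl, imidazole, DMF, rt
Reagents that add atoms: tert-butyldimethylsilyl chloride, CC(C)(C)[Si](C)(C)Cl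
Why: Standard silylation of a primary allylic alcohol; no other reactive group is present.

Step 3
Reactants: 5 (Z)-tert-butyl{[2-(iodomethylene)pent-4-en-1-yl]oxy}dimethylsilane
Product: 7 (Z)-3-{[(tert-butyldimethylsilyl)oxy]methyl}-4-iodobut-3-enal, via vicinal diol 6 (not isolated)
Conditions: OsO4 (2 mol%), NaIO4 (4 equiv), 2,6-lutidine (2 equiv), dioxane/H2O 3:1, rt; used crude
Reagents that add atoms: osmium tetroxide, O=[Os](=O)(=O)=O; sodium periodate, [Na+].[O-]I(=O)(=O)=O
Why: Lemieux–Johnson cleavage, in which the monosubstituted vinyl group is osmylated much faster than the halogen-deactivated trisubstituted iodoalkene and the lutidine buffer keeps the β,γ-unsaturated aldehyde from conjugating.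

Step 4
Reactants: 8 (R)-2-vinyloxirane; 9 lithium acetylide–ethylenediamine complex
Product: 10 (S)-hex-1-en-5-yn-3-ol
Conditions: 9 (1.5 equiv), DMSO, 15 °C to rt
Reagents that add atoms: none
Why: SN2 opening of the epoxide at its unsubstituted carbon by the acetylide without Lewis acid (no allylic or SN2′ attack), so the C8 stereocentre of 8 is carried over untouched.

Step 5
Reactants: 10 (S)-hex-1-en-5-yn-3-ol
Product: 12 (S,E)-6-iodo-5-methylhexa-1,5-dien-3-ol, via alkenylalane 11 (not isolated)
Conditions: Me3Al (3 equiv), Cp2ZrCl2 (0.3 equiv), CH2Cl2, 0 °C to rt; then I2, THF, −30 to 0 °C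
Reagents that add atoms: trimethylaluminium, C[Al](C)C; iodine, II
Why: Zirconium-catalysed syn-methylalumination (Negishi carboalumination) of the terminal alkyne, which reacts far faster than the alkene, followed by iodinolysis with retention gives the E iodoalkene with the C14 methyl cis to iodine.

Step 6
Reactants: 12 (S,E)-6-iodo-5-methylhexa-1,5-dien-3-ol
Product: 13 (S,E)-1-iodo-4-[(4-methoxybenzyl)oxy]-2-methylhexa-1,5-diene
Conditions: NaH, PMBCl, Bu4NI (cat.), THF/DMF, 0 °C to rt
Reagents that add atoms: 4-methoxybenzyl chloride, COc1ccc(CCl)cc1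
Why: Williamson etherification of the secondary alkoxide; the iodoalkene has no β-hydrogen on C10 and cannot eliminate.

Step 7
Reactants: 13 (S,E)-1-iodo-4-[(4-methoxybenzyl)oxy]-2-methylhexa-1,5-diene; 7 (Z)-3-{[(tert-butyldimethylsilyl)oxy]methyl}-4-iodobut-3-enal
Product: 15 (1Z,4RS,5E,8S)-2-{[(tert-butyldimethylsilyl)oxy]methyl}-1-iodo-8-[(4-methoxybenzyl)oxy]-6-methyldeca-1,5,9-trien-4-ol, via alkenyllithium 14 (not isolated)
Conditions: 13, t-BuLi (2.05 equiv), Et2O, −78 °C; then 7, −78 °C
Reagents that add atoms: none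
Why: Iodine–lithium exchange with retention of olefin geometry and 1,2-addition to the aldehyde forms C1–C2; no control at C2 is sought because steps 8 and 9 converge both epimers.

Step 8
Reactants: 15 (2RS)-allylic alcohol
Product: 16 (1Z,5E,8S)-2-{[(tert-butyldimethylsilyl)oxy]methyl}-1-iodo-8-[(4-methoxybenzyl)oxy]-6-methyldeca-1,5,9-trien-4-one
Conditions: Dess–Martin periodinane, NaHCO3, CH2Cl2, 0 °C; used without delay
Reagents that add atoms: none
Why: Dess–Martin oxidation of an allylic alcohol under buffered, near-neutral conditions that leave the doubly activated C3 methylene alone.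

Step 9
Reactants: 16 enone
Product: 17 (1Z,4S,5E,8S)-2-{[(tert-butyldimethylsilyl)oxy]methyl}-1-iodo-8-[(4-methoxybenzyl)oxy]-6-methyldeca-1,5,9-trien-4-ol (2S in germacrane numbering)
Conditions: (R)-2-methyl-CBS-oxazaborolidine (0.3 equiv), catecholborane (1.8 equiv), toluene, −78 °C
Reagents that add atoms: none
Why: Corey–Bakshi–Shibata reduction, in which the ketone binds the catalyst boron anti to the larger alkenyl arm and hydride is delivered to the Re face of C2, setting 2S under catalyst control without hydroboration of the olefins at −78 °C.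

Step 10
Reactants: 17 (2S)-allylic alcohol
Product: 18 (1R,2S,8S,10R)-1,10-epoxy alcohol (17 with C1=C10 converted into the oxirane, 2-OH free)
Conditions: mCPBA (1.1 equiv), NaHCO3, CH2Cl2, −20 to 0 °C
Reagents that add atoms: 3-chloroperbenzoic acid, OOC(=O)c1cccc(Cl)c1
Why: Henbest-type hydroxyl-directed epoxidation, in which A(1,3) strain between the C14 methyl (cis to C2) and the C2 substituents holds H2 in the olefin plane so the hydrogen-bonded peracid attacks the face bearing the 2S hydroxyl and gives the threo (1R,10R) epoxide, while the iodoalkene and the undirected vinyl group react far more slowly.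

Step 11
Reactants: 18 epoxy alcohol
Product: 19 (1R,2S,8S,10R)-2-O-triethylsilyl epoxide
Conditions: TESCl, imidazole, DMAP (cat.), CH2Cl2, 0 °C to rt
Reagents that add atoms: chlorotriethylsilane, CC[Si](Cl)(CC)CC
Why: Silylation with the chloride and imidazole avoids silyl triflates, which could trigger Lewis-acid opening of the neighbouring epoxide.

Step 12
Reactants: 19 TES ether; 20 methyl acrylate
Product: 21 (E)-C7=C11 methyl enoate (19 with the terminal =CH2 replaced by =CH–CO2Me)
Conditions: second-generation Hoveyda–Grubbs catalyst (5 mol%), 20 (10 equiv), CH2Cl2, 40 °C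
Reagents that add atoms: none
Why: Olefin cross metathesis of a terminal allylic ether with an excess of electron-poor acrylate is E-selective, and the hindered trisubstituted iodoalkene does not take part.

Step 13
Reactants: 21 enoate; 22 vinylmagnesium bromide
Product: 24 (1R,2S,7S,8S,10R)-7-vinyl methyl ester (vinyl on C7 anti to O8; target configuration at C7), via silyl ketene acetal 23 (not isolated)
Conditions: 22 (6 equiv), CuI (3 equiv), TMSCl (6 equiv), THF, −78 to −40 °C; then aq NH4Cl
Reagents that add atoms: none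
Why: Chlorotrimethylsilane-accelerated 1,4-addition of a magnesium divinylcuprate to a γ-alkoxy enoate, in which the C8–O bond stands antiperiplanar to the incoming reagent with H8 inside (modified Felkin–Anh), so vinyl adds anti to O8 and sets C7, and at low temperature the iodoalkene and the trisubstituted epoxide are left alone.

Step 14
Reactants: 24 vinyl ester
Product: 26 (1R,2S,7R,8S,10R)-seco-aldehyde (C6 aldehyde on C7; C11H2–CO2Me; C5 iodoalkene; 15-OTBS; 2-OTES; 8-OPMB), via vicinal diol 25 (not isolated)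
Conditions: OsO4 (2 mol%), NaIO4 (4 equiv), 2,6-lutidine (2 equiv), dioxane/H2O 3:1, rt; used crude
Reagents that add atoms: osmium tetroxide, O=[Os](=O)(=O)=O; sodium periodate, [Na+].[O-]I(=O)(=O)=O
Why: One-pot Lemieux–Johnson cleavage, in which osmylation prefers the monosubstituted vinyl group over the deactivated iodoalkene and periodate cleaves diol 25 before it can lactonise onto the ester, the buffer protecting the epimerisable C7 centre.

Step 15
Reactants: 26 seco-aldehyde
Product: 28 (1R,2S,6R,7S,8S,10R)-ten-membered hydroxy ester (6-OH, C12 methyl ester), via alkenylchromium dichloride 27 (not isolated)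
Conditions: CrCl2 (10 equiv), NiCl2 (0.1 equiv), degassed DMSO, rt, 0.002 M, slow addition of 26
Reagents that add atoms: none
Why: Divalent chromium reduces NiCl2 to zerovalent nickel, which inserts into the C5–I bond; transmetalation gives the trivalent alkenylchromium 27, which keeps the olefin geometry and adds to the C6 aldehyde, the closest known reaction type being the Nozaki–Hiyama–Kishi macrocyclization of iodoalkene aldehydes to medium-ring allylic alcohols. The ten-membered carbocycle closes by 10-exo-trig attack of C5 on the aldehyde carbon, the carbonyl oxygen staying outside the ring. The new C6 centre is controlled by C7 in a Felkin–Anh arrangement: the C8 branch (the ring tether) lies antiperiplanar to the incoming C5, which passes H7, with the CH2CO2Me arm beside the carbonyl oxygen, giving the 6R alcohol with O6 and C11 syn as the trans-fused lactone requires. The step needs chemoselectivity for the aldehyde over the ester, epoxide, silyl and PMB ethers, which the neutral organochromium provides, and ring closure must beat intermolecular coupling, which high dilution with slow addition secures. The saturated C11 methylene keeps the α-branched aldehyde from isomerising during the slow cyclization.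

Step 16
Reactants: 28 hydroxy ester
Product: 29 (1R,2S,6R,7R,8S,10R)-6,12-lactone (saturated C11; 8-OPMB; 2-OTES; 15-OTBS)
Conditions: DBU (0.3 equiv), toluene, rt
Reagents that add atoms: none
Why: Base-catalysed intramolecular transesterification (5-exo-trig acyl substitution) closes the γ-lactone trans-fused to the carbocycle because O6 and the C11 arm are syn across C6–C7, and acid is avoided so that the 1,10-epoxide is not opened transannularly by the C4=C5 olefin.

Step 17
Reactants: 29 lactone
Product: 31 11-(dimethylaminomethyl) lactone (C11 epimers), via lithium enolate 30 (not isolated)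
Conditions: LDA (LiN(iPr)2, 1.3 equiv), THF, −78 °C; then Eschenmoser's salt (CH2=NMe2 iodide), −78 to 0 °C
Reagents that add atoms: N,N-dimethylmethyleneiminium iodide, C=[N+](C)C.[I-]
Why: Mannich aminomethylation of the lactone enolate (Eschenmoser methylenation, first stage) at C11, the only enolisable position and one without a β-leaving group, the kinetic enolate being trapped at −78 °C; the C11 configuration is lost again in step 18.

Step 18
Reactants: 31 Mannich base
Product: 33 (1R,2S,6R,7R,8S,10R)-α-methylene lactone (8-OPMB; 2-OTES; 15-OTBS), via trimethylammonium iodide 32 (not isolated)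
Conditions: MeI, MeOH, rt; then NaHCO3, EtOAc/H2O, rt
Reagents that add atoms: none
Why: Exhaustive N-methylation followed by E1cB (Hofmann-type) loss of trimethylamine from the β-ammonio lactone gives the exocyclic C11=C13 olefin under weakly basic conditions.

Step 19
Reactants: 33 α-methylene lactone
Product: 34 (1R,2S,6R,7R,8S,10R)-8-hydroxy lactone (2-OTES; 15-OTBS)
Conditions: DDQ, CH2Cl2/pH 7 buffer 10:1, 0 °C
Reagents that add atoms: none
Why: Oxidative PMB ether cleavage by DDQ through a benzylic oxocarbenium ion hydrolysed by the buffer; silyl ethers, epoxide and the electron-poor methylene lactone are inert to the quinone.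

Step 20
Reactants: 34 8-hydroxy lactone; 35 angelic acid
Product: 36 (1R,2S,6R,7R,8S,10R)-8-O-angeloyl lactone (2-OTES; 15-OTBS)
Conditions: 35, 2,4,6-trichlorobenzoyl chloride, Et3N, toluene, rt; then 34, 75 °C
Reagents that add atoms: none
Why: Yamaguchi-type mixed anhydride esterification run without DMAP, conditions under which the Z (angelate) geometry is kept and a hindered secondary alcohol is still acylated.

Step 21
Reactants: 36 8-O-angeloyl lactone
Product: 37 EANPDB:COMP_00180
Conditions: HF·pyridine, pyridine, THF, 0 °C to rt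
Reagents that add atoms: none
Why: Fluoride-mediated cleavage of the secondary TES and primary TBS ethers with pyridine-buffered HF·pyridine, mild enough for the epoxide, the angelate and the methylene lactone.

**Compound list**
1 | propargyl alcohol | C#CCO | starting material
2 | allylmagnesium bromide | C=CC[Mg]Br | starting material
3 | alkenylmagnesium alkoxide (Mg cis to CH2O) | Br[Mg]/C=C(\CO[Mg]Br)CC=C | intermediate
4 | (Z)-2-(iodomethylene)pent-4-en-1-ol | I/C=C(\CO)CC=C | intermediate
5 | (Z)-tert-butyl{[2-(iodomethylene)pent-4-en-1-yl]oxy}dimethylsilane | I/C=C(\CO[Si](C)(C)C(C)(C)C)CC=C | intermediate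
6 | (Z)-4-{[(tert-butyldimethylsilyl)oxy]methyl}-5-iodopent-4-ene-1,2-diol | I/C=C(\CO[Si](C)(C)C(C)(C)C)CC(O)CO | intermediate
7 | (Z)-3-{[(tert-butyldimethylsilyl)oxy]methyl}-4-iodobut-3-enal | I/C=C(\CO[Si](C)(C)C(C)(C)C)CC=O | intermediate
8 | (R)-2-vinyloxirane | C=C[C@@H]1CO1 | starting material
9 | lithium acetylide–ethylenediamine complex | [Li+].[C-]#C.NCCN | starting material
10 | (S)-hex-1-en-5-yn-3-ol | C#CC[C@H](O)C=C | intermediate
11 | (E)-alkenyldimethylalane of 10 (aluminium alkoxide) | C[Al](C)/C=C(\C)C[C@H](O[Al](C)C)C=C | intermediate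
12 | (S,E)-6-iodo-5-methylhexa-1,5-dien-3-ol | I/C=C(\C)C[C@H](O)C=C | intermediate
13 | (S,E)-1-iodo-4-[(4-methoxybenzyl)oxy]-2-methylhexa-1,5-diene | I/C=C(\C)C[C@H](OCc1ccc(OC)cc1)C=C | intermediate
14 | (E)-alkenyllithium from 13 | [Li]/C=C(\C)C[C@H](OCc1ccc(OC)cc1)C=C | intermediate
15 | (1Z,4RS,5E,8S)-2-{[(tert-butyldimethylsilyl)oxy]methyl}-1-iodo-8-[(4-methoxybenzyl)oxy]-6-methyldeca-1,5,9-trien-4-ol | I/C=C(\CO[Si](C)(C)C(C)(C)C)CC(O)/C=C(\C)C[C@H](OCc1ccc(OC)cc1)C=C | intermediate
16 | (1Z,5E,8S)-2-{[(tert-butyldimethylsilyl)oxy]methyl}-1-iodo-8-[(4-methoxybenzyl)oxy]-6-methyldeca-1,5,9-trien-4-one | I/C=C(\CO[Si](C)(C)C(C)(C)C)CC(=O)/C=C(\C)C[C@H](OCc1ccc(OC)cc1)C=C | intermediate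
17 | (1Z,4S,5E,8S)-2-{[(tert-butyldimethylsilyl)oxy]methyl}-1-iodo-8-[(4-methoxybenzyl)oxy]-6-methyldeca-1,5,9-trien-4-ol | I/C=C(\CO[Si](C)(C)C(C)(C)C)C[C@H](O)/C=C(\C)C[C@H](OCc1ccc(OC)cc1)C=C | intermediate
18 | (1R,2S,8S,10R)-1,10-epoxy-2-ol (germacrane numbering; 5-iodo-4(5)-ene, 15-OTBS, 8-OPMB, 7-vinyl terminus) | I/C=C(\CO[Si](C)(C)C(C)(C)C)C[C@H](O)[C@H]1O[C@]1(C)C[C@H](OCc2ccc(OC)cc2)C=C | intermediate
19 | 2-O-triethylsilyl ether of 18 | I/C=C(\CO[Si](C)(C)C(C)(C)C)C[C@H](O[Si](CC)(CC)CC)[C@H]1O[C@]1(C)C[C@H](OCc2ccc(OC)cc2)C=C | intermediate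
20 | methyl acrylate | C=CC(=O)OC | starting material
21 | (E)-C7=C11 methyl enoate (C12 ester) | I/C=C(\CO[Si](C)(C)C(C)(C)C)C[C@H](O[Si](CC)(CC)CC)[C@H]1O[C@]1(C)C[C@H](OCc2ccc(OC)cc2)/C=C/C(=O)OC | intermediate
22 | vinylmagnesium bromide | C=C[Mg]Br | starting material
23 | trimethylsilyl ketene acetal of 24 | I/C=C(\CO[Si](C)(C)C(C)(C)C)C[C@H](O[Si](CC)(CC)CC)[C@H]1O[C@]1(C)C[C@H](OCc2ccc(OC)cc2)[C@H](C=C)C=C(OC)O[Si](C)(C)C | intermediate
24 | (1R,2S,7S,8S,10R)-7-vinyl methyl ester (vinyl anti to O8) | I/C=C(\CO[Si](C)(C)C(C)(C)C)C[C@H](O[Si](CC)(CC)CC)[C@H]1O[C@]1(C)C[C@H](OCc2ccc(OC)cc2)[C@H](C=C)CC(=O)OC | intermediate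
25 | vicinal diol from the vinyl group of 24 | I/C=C(\CO[Si](C)(C)C(C)(C)C)C[C@H](O[Si](CC)(CC)CC)[C@H]1O[C@]1(C)C[C@H](OCc2ccc(OC)cc2)[C@H](C(O)CO)CC(=O)OC | intermediate
26 | (1R,2S,7R,8S,10R)-seco-aldehyde: C5 iodoalkene, C6 aldehyde, 1,10-epoxide, 8-OPMB, C11H2–CO2Me | I/C=C(\CO[Si](C)(C)C(C)(C)C)C[C@H](O[Si](CC)(CC)CC)[C@H]1O[C@]1(C)C[C@H](OCc2ccc(OC)cc2)[C@H](C=O)CC(=O)OC | intermediate
27 | C5 alkenylchromium dichloride of 26 | Cl[Cr](Cl)/C=C(\CO[Si](C)(C)C(C)(C)C)C[C@H](O[Si](CC)(CC)CC)[C@H]1O[C@]1(C)C[C@H](OCc2ccc(OC)cc2)[C@H](C=O)CC(=O)OC | intermediate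
28 | (1R,2S,6R,7S,8S,10R)-ten-membered 6-hydroxy C12 methyl ester | COC(=O)C[C@H]1[C@H](O)/C=C(\CO[Si](C)(C)C(C)(C)C)C[C@H](O[Si](CC)(CC)CC)[C@H]2O[C@]2(C)C[C@@H]1OCc1ccc(OC)cc1 | intermediate
29 | (1R,2S,6R,7R,8S,10R)-6,12-lactone, C11 saturated | C1C(=O)O[C@@H]2/C=C(\CO[Si](C)(C)C(C)(C)C)C[C@H](O[Si](CC)(CC)CC)[C@H]3O[C@]3(C)C[C@H](OCc4ccc(OC)cc4)[C@@H]12 | intermediate
30 | lithium enolate of 29 | C1=C(O[Li])O[C@@H]2/C=C(\CO[Si](C)(C)C(C)(C)C)C[C@H](O[Si](CC)(CC)CC)[C@H]3O[C@]3(C)C[C@H](OCc4ccc(OC)cc4)[C@@H]12 | intermediate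
31 | 11-(dimethylaminomethyl) lactone (C11 epimers) | CN(C)CC1C(=O)O[C@@H]2/C=C(\CO[Si](C)(C)C(C)(C)C)C[C@H](O[Si](CC)(CC)CC)[C@H]3O[C@]3(C)C[C@H](OCc4ccc(OC)cc4)[C@@H]12 | intermediate
32 | 11-(trimethylammoniomethyl) lactone iodide | C[N+](C)(C)CC1C(=O)O[C@@H]2/C=C(\CO[Si](C)(C)C(C)(C)C)C[C@H](O[Si](CC)(CC)CC)[C@H]3O[C@]3(C)C[C@H](OCc4ccc(OC)cc4)[C@@H]12.[I-] | intermediate
33 | α-methylene lactone, 8-OPMB, 2-OTES, 15-OTBS | C=C1C(=O)O[C@@H]2/C=C(\CO[Si](C)(C)C(C)(C)C)C[C@H](O[Si](CC)(CC)CC)[C@H]3O[C@]3(C)C[C@H](OCc4ccc(OC)cc4)[C@@H]12 | intermediate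
34 | 8-hydroxy α-methylene lactone, 2-OTES, 15-OTBS | C=C1C(=O)O[C@@H]2/C=C(\CO[Si](C)(C)C(C)(C)C)C[C@H](O[Si](CC)(CC)CC)[C@H]3O[C@]3(C)C[C@H](O)[C@@H]12 | intermediate
35 | angelic acid, (Z)-2-methylbut-2-enoic acid | C/C=C(/C)C(=O)O | starting material
36 | 8-O-angeloyl lactone, 2-OTES, 15-OTBS | C=C1C(=O)O[C@@H]2/C=C(\CO[Si](C)(C)C(C)(C)C)C[C@H](O[Si](CC)(CC)CC)[C@H]3O[C@]3(C)C[C@H](OC(=O)/C(C)=C\C)[C@@H]12 | intermediate
37 | EANPDB:COMP_00180 | C=C1C(=O)O[C@@H]2/C=C(\CO)C[C@H](O)[C@H]3O[C@]3(C)C[C@H](OC(=O)/C(C)=C\C)[C@@H]12 | target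

**Totals**
Total step count: 21.
Longest linear sequence: 18 steps (steps 4–6, then 7–21; the branch through steps 1–3 is equally long).

**Steps most likely to fail**

1. Step 15. The alkenylchromium may attack the wrong face of the C6 aldehyde, since chelation of chromium between the aldehyde and the O8 ether would favour the 6S alcohol, and intermolecular coupling may compete with ring closure. Fallback: it sets out from 26. The cyclisation is run as in step 15, and the (6S)-hydroxy ester F1 that then predominates is saponified (LiOH, THF/H2O) to the (6S)-hydroxy acid F2. F2 is closed by an intramolecular Mitsunobu lactonisation (PPh3, DIAD, toluene, high dilution) with inversion at C6, which gives the trans-fused lactone and comes back to the route at 29.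

2. Step 13. Facial selectivity at C7 may be lower than in simpler γ-alkoxy enoates, and the cuprate may exchange or couple at the C5 iodide. Fallback: it sets out from 21. The vinyl group is delivered under catalyst control by a Hayashi–Miyaura addition: potassium vinyltrifluoroborate, [Rh(OH)(cod)]2 (monovalent rhodium) and the BINAP enantiomer matched to the substrate bias, Et3N, dioxane/H2O, 40 °C. This gives 24 directly without organocopper species and comes back at 24; it makes no compound outside the list (F0).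

3. Step 7. The basic alkenyllithium may deprotonate aldehyde 7 at C3, and the aldehyde double bond may drift into conjugation. Fallback: it sets out from 7. Pinnick oxidation (NaClO2, NaH2PO4, 2-methyl-2-butene) gives the carboxylic acid F3, and coupling with N,O-dimethylhydroxylamine hydrochloride (EDC·HCl, iPr2NEt) gives the Weinreb amide F4. Acylation of alkenyllithium 14 with F4 gives the enone directly; step 8 is skipped and the route is rejoined at 16.

**Further compounds**
F1 | step 15 | (6S)-ten-membered hydroxy ester, C6 epimer of 28 | COC(=O)C[C@H]1[C@@H](O)/C=C(\CO[Si](C)(C)C(C)(C)C)C[C@H](O[Si](CC)(CC)CC)[C@H]2O[C@]2(C)C[C@@H]1OCc1ccc(OC)cc1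
F2 | step 15 | (6S)-hydroxy acid | OC(=O)C[C@H]1[C@@H](O)/C=C(\CO[Si](C)(C)C(C)(C)C)C[C@H](O[Si](CC)(CC)CC)[C@H]2O[C@]2(C)C[C@@H]1OCc1ccc(OC)cc1
F0 | step 13 | none | none
F3 | step 7 | (Z)-3-{[(tert-butyldimethylsilyl)oxy]methyl}-4-iodobut-3-enoic acid | I/C=C(\CO[Si](C)(C)C(C)(C)C)CC(=O)O
F4 | step 7 | (Z)-3-{[(tert-butyldimethylsilyl)oxy]methyl}-4-iodo-N-methoxy-N-methylbut-3-enamide | I/C=C(\CO[Si](C)(C)C(C)(C)C)CC(=O)N(C)OC
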